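**Plan**

Numbering (spiro[5.5]undecane): ring B is C1–C5 with C2 = CHBr and C3 = C(Me)OH; C6 is the spiro carbon; ring A is C7–C11 with C7(Me)=C8H, C10 = CHBr and C11 = CMe2.
Cuts, in retrosynthetic order: C7=C8 (ring-closing metathesis), C7=CH2 and C7–CH3 (both from a lactone carbonyl), C9–CH= (triflate/vinyl coupling), C10–Br, C3–O together with C2–Br (bromolactonisation), C6–C11 (Ireland–Claisen). The metathesis is possible because the ring A olefin lies between C6, which can carry C7 as an isopropenyl group, and the C9H2–C10HBr–C11Me2 arm, which can end in a vinyl group; the adjacent fully substituted C6 and C11 pre-fold this 1,7-diene.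
Forward: ring B is the carbocycle of (S)-limonene. Its isopropenyl group is cut down to a carboxyl group, a prenyl ester rearranges to join C11 to C6, the side chain is grown out to C8, and ring A closes last.
Stereochemistry: the limonene stereocentre sets a trans-diaxial bromo ether, and its axial bromine steers the sigmatropic shift at C6. This sense of attack (anti to bromine) is the reason the mirror-image limonene is used. The two relay centres are then erased, and the carboxyl group on C6 delivers O to C3 and Br anti to C2. C10 is set by enamine catalysis.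

Key step: step 15

Assumption: (S)-limonene is used at high enantiomeric purity; if a commercial lot falls short, the deficit would be removed by recrystallising acid 12 as an amine salt or bromolactone 13.

**Route**

Step 1
Reactants: 1 (S)-limonene
Product: 2 (1R,2R,4S)-2-bromo-1-methoxy-1-methyl-4-(prop-1-en-2-yl)cyclohexane
Conditions: NBS (1.0 equiv), MeOH, 0 °C, dark
Reagents that add atoms: N-bromosuccinimide (O=C1CCC(=O)N1Br); methanol (CO)
Why: Alkoxybromination (cohalogenation) picks the more electron-rich trisubstituted ring olefin over the isopropenyl group, and methanol opens the bromonium ion at the tertiary carbon in the trans-diaxial mode fixed by the equatorial isopropenyl group, so C–O and C–Br are both set by the limonene stereocentre.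

Step 2
Reactants: 2 (1R,2R,4S)-2-bromo-1-methoxy-1-methyl-4-(prop-1-en-2-yl)cyclohexane
Product: 4 1-[(1S,3R,4R)-3-bromo-4-methoxy-4-methylcyclohexyl]ethan-1-one, via ozonide 3 (not isolated)
Conditions: O3, CH2Cl2, −78 °C; then Me2S, −78 → 25 °C
Reagents that add atoms: ozone ([O-][O+]=O)
Why: Ozonolysis with reductive work-up cleaves the only olefin left to the methyl ketone through secondary ozonide 3, the neopentylic bromide and the methyl ether being inert to ozone and no stereocentre being touched.

Step 3
Reactants: 4 1-[(1S,3R,4R)-3-bromo-4-methoxy-4-methylcyclohexyl]ethan-1-one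
Product: 6 (1S,3R,4R)-3-bromo-4-methoxy-4-methylcyclohexane-1-carboxylic acid, via tribromomethyl ketone 5 (not isolated)
Conditions: Br2, NaOH, H2O/1,4-dioxane, 0 → 20 °C; then HCl
Reagents that add atoms: sodium hydroxide ([Na+].[OH-])
Why: Haloform degradation: exhaustive α-bromination of the methyl group gives tribromomethyl ketone 5, which hydroxide cleaves to the carboxylate and bromoform; epimerisation at the ring carbon next to the carbonyl group would be harmless because that carbon becomes trigonal in step 5, and the neopentylic, β-oxygenated bromide is slow to react with hydroxide at 0 °C.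

Step 4
Reactants: 6 (1S,3R,4R)-3-bromo-4-methoxy-4-methylcyclohexane-1-carboxylic acid; 7 3-methylbut-2-en-1-ol
Product: 8 3-methylbut-2-en-1-yl (1S,3R,4R)-3-bromo-4-methoxy-4-methylcyclohexane-1-carboxylate
Conditions: DCC, DMAP (cat.), CH2Cl2, 0 → 25 °C
Reagents that add atoms: 3-methylbut-2-en-1-ol 7 (CC(C)=CCO)
Why: Steglich esterification of a secondary carboxylic acid with a primary allylic alcohol under neutral conditions, which leaves the bromo ether and all stereocentres alone.

Step 5
Reactants: 8 3-methylbut-2-en-1-yl (1S,3R,4R)-3-bromo-4-methoxy-4-methylcyclohexane-1-carboxylate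
Product: 11 (1R,3R,4R)-3-bromo-4-methoxy-4-methyl-1-(2-methylbut-3-en-2-yl)cyclohexane-1-carboxylic acid, via silyl ketene acetal 9 (not isolated), via trimethylsilyl ester 10 (not isolated)
Conditions: LDA (LiN(iPr)2), TMSCl/Et3N (present from the start), THF, −78 °C; then 25 → 60 °C; 1 M HCl; chromatography
Reagents that add atoms: none
Why: Ireland–Claisen rearrangement: the ester enolate is silylated as it forms, so that it cannot displace the neopentylic bromide, and ketene acetal 9 rearranges through a chair-like [3,3] transition state in which the prenyl terminus bonds to the ring carbon from the face anti to the axial C–Br bond two atoms away (bromine and methoxy trans-diaxial, methyl equatorial in the favoured chair), the 1,3-diaxial control familiar from alkylations of exocyclic cyclohexane ester enolates, which sets the quaternary stereocentre with CMe2 trans to bromine; the minor epimer would be removed by chromatography at this stage.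

Step 6
Reactants: 11 (1R,3R,4R)-3-bromo-4-methoxy-4-methyl-1-(2-methylbut-3-en-2-yl)cyclohexane-1-carboxylic acid
Product: 12 (R)-4-methyl-1-(2-methylbut-3-en-2-yl)cyclohex-3-ene-1-carboxylic acid
Conditions: Zn dust, AcOH, THF, 50 °C
Reagents that add atoms: none
Why: Zinc-induced reductive anti-elimination of the vicinal bromo ether (Boord olefin synthesis) proceeds from the trans-diaxial arrangement already present, restores the trisubstituted ring olefin and erases the two relay stereocentres, so that the quaternary carbon is now the only stereocentre.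

Step 7
Reactants: 12 (R)-4-methyl-1-(2-methylbut-3-en-2-yl)cyclohex-3-ene-1-carboxylic acid
Product: 13 (1S,4R,6S)-6-bromo-1-methyl-4-(2-methylbut-3-en-2-yl)-2-oxabicyclo[2.2.2]octan-3-one
Conditions: NBS, NaHCO3, MeCN, 0 °C, dark
Reagents that add atoms: N-bromosuccinimide (O=C1CCC(=O)N1Br)
Why: Bromolactonisation: the carboxylate, held axial because the CMe2 group takes the equatorial site, opens the bromonium ion of the trisubstituted olefin at its tertiary carbon across the ring (Markovnikov 1,4-closure, the mode by which α-terpineol closes to the 1,8-cineole skeleton), so the C–O bond is necessarily cis to the carbonyl carbon on the quaternary centre and bromine enters anti at the neighbouring carbon, while the monosubstituted vinyl group is far less reactive toward the bromonium donor.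

Step 8
Reactants: 13 (1S,4R,6S)-6-bromo-1-methyl-4-(2-methylbut-3-en-2-yl)-2-oxabicyclo[2.2.2]octan-3-one
Product: 15 (1S,4R,6S)-6-bromo-4-(4-hydroxy-2-methylbutan-2-yl)-1-methyl-2-oxabicyclo[2.2.2]octan-3-one, via B-alkyl-9-BBN adduct 14 (not isolated)
Conditions: 9-BBN, THF, 0 → 25 °C; then H2O2, aq NaOAc, 0 °C
Reagents that add atoms: hydrogen peroxide (OO)
Why: Hydroboration–oxidation: 9-BBN adds to the neopentylic vinyl group at its terminal carbon and buffered peroxide oxidation gives the primary alcohol without opening the hindered bridged lactone or touching the secondary bromide; no stereocentre is formed.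

Step 9
Reactants: 15 (1S,4R,6S)-6-bromo-4-(4-hydroxy-2-methylbutan-2-yl)-1-methyl-2-oxabicyclo[2.2.2]octan-3-one
Product: 16 3-[(1S,4R,6S)-6-bromo-1-methyl-3-oxo-2-oxabicyclo[2.2.2]octan-4-yl]-3-methylbutanal
Conditions: Dess–Martin periodinane, NaHCO3, CH2Cl2, 0 → 25 °C
Reagents that add atoms: none
Why: Dess–Martin oxidation takes the primary alcohol to the aldehyde under buffered conditions; no stereocentre is involved.

Step 10
Reactants: 16 3-[(1S,4R,6S)-6-bromo-1-methyl-3-oxo-2-oxabicyclo[2.2.2]octan-4-yl]-3-methylbutanal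
Product: 18 (1S,4R,6S)-6-bromo-4-[(3S)-3-bromo-4-hydroxy-2-methylbutan-2-yl]-1-methyl-2-oxabicyclo[2.2.2]octan-3-one, via α-bromo aldehyde 17 (not isolated)
Conditions: (S)-2-{bis[3,5-bis(trifluoromethyl)phenyl][(trimethylsilyl)oxy]methyl}pyrrolidine (20 mol %), PhCO2H (20 mol %), 4,4-dibromo-2,6-di-tert-butylcyclohexa-2,5-dien-1-one, CH2Cl2/pentane, −40 °C; then NaBH4, MeOH, −40 → 0 °C
Reagents that add atoms: 4,4-dibromo-2,6-di-tert-butylcyclohexa-2,5-dien-1-one (CC(C)(C)C1=CC(Br)(Br)C=C(C(C)(C)C)C1=O)
Why: Enamine-catalysed asymmetric α-bromination: the E-enamine formed with the (S)-diarylprolinol silyl ether is brominated on the face away from the diaryl(silyloxy)methyl group, which under reagent control gives the (S)-bromo aldehyde 17 (a β-quaternary aldehyde of the 3,3-dimethylbutanal type), and reduction with NaBH4 in the same flask secures the stereocentre as the bromo alcohol before it can epimerise.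

Step 11
Reactants: 18 (1S,4R,6S)-6-bromo-4-[(3S)-3-bromo-4-hydroxy-2-methylbutan-2-yl]-1-methyl-2-oxabicyclo[2.2.2]octan-3-one
Product: 19 (2S)-2-bromo-3-[(1S,4R,6S)-6-bromo-1-methyl-3-oxo-2-oxabicyclo[2.2.2]octan-4-yl]-3-methylbutyl trifluoromethanesulfonate
Conditions: Tf2O, 2,6-lutidine, CH2Cl2, −78 °C; used at once
Reagents that add atoms: trifluoromethanesulfonic anhydride (O=S(=O)(OS(=O)(=O)C(F)(F)F)C(F)(F)F)
Why: Triflation of the primary alcohol with Tf2O and a hindered pyridine base at low temperature; the adjacent CHBr stereocentre takes no part.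

Step 12
Reactants: 19 (2S)-2-bromo-3-[(1S,4R,6S)-6-bromo-1-methyl-3-oxo-2-oxabicyclo[2.2.2]octan-4-yl]-3-methylbutyl trifluoromethanesulfonate; 20 vinylmagnesium bromide
Product: 21 (1S,4R,6S)-6-bromo-4-[(3R)-3-bromo-2-methylhex-5-en-2-yl]-1-methyl-2-oxabicyclo[2.2.2]octan-3-one
Conditions: CH2=CHMgBr, CuI (10 mol %), THF, −78 → −30 °C
Reagents that add atoms: vinylmagnesium bromide 20 (C=C[Mg]Br)
Why: CuI-catalysed coupling of the primary alkyl triflate with the vinyl Grignard reagent (SN2 displacement by a vinylcuprate) at low temperature; the lactone carbonyl next to the bridgehead quaternary carbon is too hindered to be attacked, and the CHBr centre is untouched, its descriptor changing from S to R only because the priorities of its neighbours change.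

Step 13
Reactants: 21 (1S,4R,6S)-6-bromo-4-[(3R)-3-bromo-2-methylhex-5-en-2-yl]-1-methyl-2-oxabicyclo[2.2.2]octan-3-one
Product: 23 1-{(1R,3S,4S)-3-bromo-1-[(3R)-3-bromo-2-methylhex-5-en-2-yl]-4-hydroxy-4-methylcyclohexyl}ethan-1-one, via lithium hemiketalate 22 (not isolated)
Conditions: MeLi (1.1 equiv), THF, −78 °C; then H2O
Reagents that add atoms: methyllithium ([Li]C)
Why: Addition of one equivalent of MeLi to the lactone gives lithium hemiketalate 22, whose collapse is driven by release of the strain of the bicyclo[2.2.2] lactone and delivers the methyl ketone beside the tertiary alkoxide; a second addition to a ketone flanked by two fully substituted carbons is slow at −78 °C, and the equatorial alkoxide is not antiperiplanar to the equatorial bromine, so no epoxide forms.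

Step 14
Reactants: 23 1-{(1R,3S,4S)-3-bromo-1-[(3R)-3-bromo-2-methylhex-5-en-2-yl]-4-hydroxy-4-methylcyclohexyl}ethan-1-one
Product: 24 (1S,2S,4S)-2-bromo-4-[(3R)-3-bromo-2-methylhex-5-en-2-yl]-1-methyl-4-(prop-1-en-2-yl)cyclohexan-1-ol
Conditions: Tebbe reagent Cp2Ti(μ-CH2)(μ-Cl)AlMe2 (3 equiv), pyridine (cat.), THF/toluene, −40 → 25 °C; then aq NaOH
Reagents that add atoms: Tebbe reagent (C[Al-]1(C)C[Ti](C2C=CC=C2)(C2C=CC=C2)[Cl+]1)
Why: Tebbe methylenation (carbonyl olefination by the titanium methylidene through an oxatitanacyclobutane) converts the very hindered methyl ketone into the isopropenyl group without base, the tertiary alcohol being carried as its titanium alkoxide until work-up; no stereocentre is involved.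

Step 15
Reactants: 24 (1S,2S,4S)-2-bromo-4-[(3R)-3-bromo-2-methylhex-5-en-2-yl]-1-methyl-4-(prop-1-en-2-yl)cyclohexan-1-ol
Product: 25 (2S,3S,6S,10R)-2,10-dibromo-3,7,11,11-tetramethylspiro[5.5]undec-7-en-3-ol
Conditions: second-generation Grubbs catalyst (H2IMes)(PCy3)Cl2Ru=CHPh (5–10 mol %), CH2Cl2 (0.005 M), 40 °C
Reagents that add atoms: none
Why: Ring-closing olefin metathesis: the ruthenium benzylidene exchanges onto the monosubstituted terminal olefin, the resulting alkylidene adds across the isopropenyl group to a ruthenacyclobutane, and cycloreversion releases the trisubstituted C7=C8 olefin and, after turnover, ethylene. The closest known reaction type is the closure of 1-methylcyclohexenes that carry an allylic quaternary carbon from 1,7-dienes with this catalyst. Ring A, the six-membered carbocycle, closes by formation of the C7=C8 double bond between the isopropenyl carbon on the spiro centre and the CH of the allyl terminus. No stereocentre is formed; all four are already present in 24. The step needs cyclisation to outrun intermolecular metathesis, which the two adjacent fully substituted carbons C6 and C11 secure by holding the olefins close, while the hindered isopropenyl group cannot homodimerise and the free tertiary alcohol and both secondary bromides are tolerated.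

**Compound list**

1 | (S)-limonene, (4S)-1-methyl-4-(prop-1-en-2-yl)cyclohex-1-ene | CC1=CC[C@H](CC1)C(C)=C | starting material
2 | (1R,2R,4S)-2-bromo-1-methoxy-1-methyl-4-(prop-1-en-2-yl)cyclohexane | C=C(C)[C@H]1CC[C@@](C)(OC)[C@H](Br)C1 | intermediate
3 | 3-[(1S,3R,4R)-3-bromo-4-methoxy-4-methylcyclohexyl]-3-methyl-1,2,4-trioxolane (ozonide, not isolated) | CC1(OCOO1)[C@H]1CC[C@@](C)(OC)[C@H](Br)C1 | intermediate
4 | 1-[(1S,3R,4R)-3-bromo-4-methoxy-4-methylcyclohexyl]ethan-1-one | CC(=O)[C@H]1CC[C@@](C)(OC)[C@H](Br)C1 | intermediate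
5 | 2,2,2-tribromo-1-[(1S,3R,4R)-3-bromo-4-methoxy-4-methylcyclohexyl]ethan-1-one (not isolated) | BrC(Br)(Br)C(=O)[C@H]1CC[C@@](C)(OC)[C@H](Br)C1 | intermediate
6 | (1S,3R,4R)-3-bromo-4-methoxy-4-methylcyclohexane-1-carboxylic acid | OC(=O)[C@H]1CC[C@@](C)(OC)[C@H](Br)C1 | intermediate
7 | 3-methylbut-2-en-1-ol | CC(C)=CCO | starting material
8 | 3-methylbut-2-en-1-yl (1S,3R,4R)-3-bromo-4-methoxy-4-methylcyclohexane-1-carboxylate | CC(C)=CCOC(=O)[C@H]1CC[C@@](C)(OC)[C@H](Br)C1 | intermediate
9 | {[(3R,4R)-3-bromo-4-methoxy-4-methylcyclohexylidene][(3-methylbut-2-en-1-yl)oxy]methoxy}trimethylsilane (silyl ketene acetal, either olefin geometry, not isolated) | CC(C)=CCOC(O[Si](C)(C)C)=C1CC[C@@](C)(OC)[C@H](Br)C1 | intermediate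
10 | trimethylsilyl (1R,3R,4R)-3-bromo-4-methoxy-4-methyl-1-(2-methylbut-3-en-2-yl)cyclohexane-1-carboxylate (not isolated) | C=CC(C)(C)[C@@]1(C(=O)O[Si](C)(C)C)CC[C@@](C)(OC)[C@H](Br)C1 | intermediate
11 | (1R,3R,4R)-3-bromo-4-methoxy-4-methyl-1-(2-methylbut-3-en-2-yl)cyclohexane-1-carboxylic acid | C=CC(C)(C)[C@@]1(C(=O)O)CC[C@@](C)(OC)[C@H](Br)C1 | intermediate
12 | (R)-4-methyl-1-(2-methylbut-3-en-2-yl)cyclohex-3-ene-1-carboxylic acid | C=CC(C)(C)[C@@]1(C(=O)O)CCC(C)=CC1 | intermediate
13 | (1S,4R,6S)-6-bromo-1-methyl-4-(2-methylbut-3-en-2-yl)-2-oxabicyclo[2.2.2]octan-3-one | C=CC(C)(C)[C@]12CC[C@](C)(OC1=O)[C@@H](Br)C2 | intermediate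
14 | 9-{3-[(1S,4R,6S)-6-bromo-1-methyl-3-oxo-2-oxabicyclo[2.2.2]octan-4-yl]-3-methylbutyl}-9-borabicyclo[3.3.1]nonane (not isolated) | C1CCC2CCCC1B2CCC(C)(C)[C@]12CC[C@](C)(OC1=O)[C@@H](Br)C2 | intermediate
15 | (1S,4R,6S)-6-bromo-4-(4-hydroxy-2-methylbutan-2-yl)-1-methyl-2-oxabicyclo[2.2.2]octan-3-one | OCCC(C)(C)[C@]12CC[C@](C)(OC1=O)[C@@H](Br)C2 | intermediate
16 | 3-[(1S,4R,6S)-6-bromo-1-methyl-3-oxo-2-oxabicyclo[2.2.2]octan-4-yl]-3-methylbutanal | O=CCC(C)(C)[C@]12CC[C@](C)(OC1=O)[C@@H](Br)C2 | intermediate
17 | (2S)-2-bromo-3-[(1S,4R,6S)-6-bromo-1-methyl-3-oxo-2-oxabicyclo[2.2.2]octan-4-yl]-3-methylbutanal (not isolated) | O=C[C@@H](Br)C(C)(C)[C@]12CC[C@](C)(OC1=O)[C@@H](Br)C2 | intermediate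
18 | (1S,4R,6S)-6-bromo-4-[(3S)-3-bromo-4-hydroxy-2-methylbutan-2-yl]-1-methyl-2-oxabicyclo[2.2.2]octan-3-one | OC[C@@H](Br)C(C)(C)[C@]12CC[C@](C)(OC1=O)[C@@H](Br)C2 | intermediate
19 | (2S)-2-bromo-3-[(1S,4R,6S)-6-bromo-1-methyl-3-oxo-2-oxabicyclo[2.2.2]octan-4-yl]-3-methylbutyl trifluoromethanesulfonate | O=S(=O)(OC[C@@H](Br)C(C)(C)[C@]12CC[C@](C)(OC1=O)[C@@H](Br)C2)C(F)(F)F | intermediate
20 | vinylmagnesium bromide | C=C[Mg]Br | starting material
21 | (1S,4R,6S)-6-bromo-4-[(3R)-3-bromo-2-methylhex-5-en-2-yl]-1-methyl-2-oxabicyclo[2.2.2]octan-3-one | C=CC[C@@H](Br)C(C)(C)[C@]12CC[C@](C)(OC1=O)[C@@H](Br)C2 | intermediate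
22 | lithium (1S,4R,6S)-6-bromo-4-[(3R)-3-bromo-2-methylhex-5-en-2-yl]-1,3-dimethyl-2-oxabicyclo[2.2.2]octan-3-olate (hemiketalate, not isolated) | C=CC[C@@H](Br)C(C)(C)[C@]12CC[C@](C)(OC1(C)[O-])[C@@H](Br)C2.[Li+] | intermediate
23 | 1-{(1R,3S,4S)-3-bromo-1-[(3R)-3-bromo-2-methylhex-5-en-2-yl]-4-hydroxy-4-methylcyclohexyl}ethan-1-one | C=CC[C@@H](Br)C(C)(C)[C@@]1(C(C)=O)CC[C@](C)(O)[C@@H](Br)C1 | intermediate
24 | (1S,2S,4S)-2-bromo-4-[(3R)-3-bromo-2-methylhex-5-en-2-yl]-1-methyl-4-(prop-1-en-2-yl)cyclohexan-1-ol | C=CC[C@@H](Br)C(C)(C)[C@@]1(C(C)=C)CC[C@](C)(O)[C@@H](Br)C1 | intermediate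
25 | (2S,3S,6S,10R)-2,10-dibromo-3,7,11,11-tetramethylspiro[5.5]undec-7-en-3-ol | CC1=CC[C@@H](Br)C(C)(C)[C@]12CC[C@](C)(O)[C@@H](Br)C2 | target

Total step count: 15. Longest linear sequence: 15 steps, from (S)-limonene 1 to 25.

**Steps most likely to fail**

Step 5. The process at risk is loss of facial control in the sigmatropic shift: part of the ketene acetal may react through the ring-flipped chair in which bromine is equatorial and no longer shields one face. That would lower the enantiomeric purity of everything after step 6. A second risk is enolate-triggered loss of bromide before silylation. The fallback gives up the relay and resolves the quaternary acid instead. It sets out from 3-methylbut-2-en-1-ol 7, which is esterified (DCC, DMAP) with commercially available racemic 4-methylcyclohex-3-ene-1-carboxylic acid F1 to the racemic prenyl ester F2. LDA and TMSCl give the silyl ketene acetal F3, which rearranges on warming to the trimethylsilyl ester F4 and, after acidic work-up, to the racemic quaternary acid F5. Classical resolution by crystallisation of the 1-phenylethylammonium salt of the (R)-acid F6 (with the enantiomer of the amine found by trial to make that salt the less soluble) and acidification bring the route back at 12.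

Step 12. The process at risk is elimination instead of substitution: attack of the vinylcuprate at bromine with reductive 1,2-elimination to the olefin, or base-induced loss of triflic acid. The fallback replaces the vinyl metal by a smaller, non-reducing carbon nucleophile and adjusts the oxidation level afterwards. It sets out from triflate 19, which is displaced with LiC≡CSiMe3 (THF/DMPU, −78 → −20 °C) to give the silyl alkyne F7. K2CO3 in MeOH frees the terminal alkyne F8, and semihydrogenation with H2 over Lindlar catalyst (Pd on CaCO3 poisoned with Pb(OAc)2, quinoline) comes back at 21.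

Step 10. The process at risk is slow enamine formation or weak facial control with the very hindered neopentylic aldehyde, and partial epimerisation of the bromo aldehyde before it is reduced. The fallback replaces catalyst control by a covalently bound oxazolidinone auxiliary. It sets out from aldehyde 16, which NaClO2/NaH2PO4/2-methylbut-2-ene oxidises to the carboxylic acid F9. DCC/DMAP coupling with (S)-4-benzyloxazolidin-2-one gives the imide F10. Bu2BOTf and iPr2NEt form the (Z)-boron enolate F11, which NBS brominates on the face away from the benzyl group to give the (2S)-bromo imide F12. LiBH4 in wet THF at 0 °C removes the auxiliary reductively and comes back at 18.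

**Further compounds**

F1 | step 5 | racemic 4-methylcyclohex-3-ene-1-carboxylic acid | CC1=CCC(CC1)C(=O)O
F2 | step 5 | racemic 3-methylbut-2-en-1-yl 4-methylcyclohex-3-ene-1-carboxylate | CC1=CCC(CC1)C(=O)OCC=C(C)C
F3 | step 5 | trimethyl{(4-methylcyclohex-3-en-1-ylidene)[(3-methylbut-2-en-1-yl)oxy]methoxy}silane | CC1=CCC(CC1)=C(OCC=C(C)C)O[Si](C)(C)C
F4 | step 5 | racemic trimethylsilyl 4-methyl-1-(2-methylbut-3-en-2-yl)cyclohex-3-ene-1-carboxylate | CC1=CCC(CC1)(C(C)(C)C=C)C(=O)O[Si](C)(C)C
F5 | step 5 | racemic 4-methyl-1-(2-methylbut-3-en-2-yl)cyclohex-3-ene-1-carboxylic acid | CC1=CCC(CC1)(C(C)(C)C=C)C(=O)O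
F6 | step 5 | 1-phenylethylammonium (R)-4-methyl-1-(2-methylbut-3-en-2-yl)cyclohex-3-ene-1-carboxylate (amine as a single enantiomer, its stereocentre left unspecified in the SMILES) | CC([NH3+])c1ccccc1.[O-]C(=O)[C@]1(C(C)(C)C=C)CCC(C)=CC1
F7 | step 12 | (1S,4R,6S)-6-bromo-4-[(3R)-3-bromo-2-methyl-6-(trimethylsilyl)hex-5-yn-2-yl]-1-methyl-2-oxabicyclo[2.2.2]octan-3-one | C[Si](C)(C)C#CC[C@@H](Br)C(C)(C)[C@]12CC[C@](C)(OC1=O)[C@@H](Br)C2
F8 | step 12 | (1S,4R,6S)-6-bromo-4-[(3R)-3-bromo-2-methylhex-5-yn-2-yl]-1-methyl-2-oxabicyclo[2.2.2]octan-3-one | C#CC[C@@H](Br)C(C)(C)[C@]12CC[C@](C)(OC1=O)[C@@H](Br)C2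
F9 | step 10 | 3-[(1S,4R,6S)-6-bromo-1-methyl-3-oxo-2-oxabicyclo[2.2.2]octan-4-yl]-3-methylbutanoic acid | OC(=O)CC(C)(C)[C@]12CC[C@](C)(OC1=O)[C@@H](Br)C2
F10 | step 10 | (4S)-4-benzyl-3-{3-[(1S,4R,6S)-6-bromo-1-methyl-3-oxo-2-oxabicyclo[2.2.2]octan-4-yl]-3-methylbutanoyl}oxazolidin-2-one | O=C(CC(C)(C)[C@]12CC[C@](C)(OC1=O)[C@@H](Br)C2)N1[C@@H](Cc2ccccc2)COC1=O
F11 | step 10 | dibutylboron (Z)-enolate of imide F10 | CCCCB(CCCC)O/C(=C\C(C)(C)[C@]12CC[C@](C)(OC1=O)[C@@H](Br)C2)N1[C@@H](Cc2ccccc2)COC1=O
F12 | step 10 | (4S)-4-benzyl-3-{(2S)-2-bromo-3-[(1S,4R,6S)-6-bromo-1-methyl-3-oxo-2-oxabicyclo[2.2.2]octan-4-yl]-3-methylbutanoyl}oxazolidin-2-one | O=C([C@@H](Br)C(C)(C)[C@]12CC[C@](C)(OC1=O)[C@@H](Br)C2)N1[C@@H](Cc2ccccc2)COC1=O
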